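The whole route hinges on the C9–C10 bond of ring B. In the target, ring A carries its C3 oxygen para to the quaternary C10 (C20 methyl), with the C4 methyl ortho and C5 meta, so ring A is taken from a 2,4-dimethylphenol tethered at its 3-position (C5). One iridium-catalysed asymmetric allylic dearomatisation lets the phenolate para carbon C10 attack the substituted allyl terminus C9. This closes ring B, sets C9 and C10, and leaves a C9 vinyl group and a dienone for the later C4/C3 chemistry. The precursor is this phenol bearing a C6–C7 ethylene link, a C8 dioxolane and an (E)-allylic methyl carbonate (C9, C11, C12).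

Key step: step 10

Remark (assumptions): labdane numbering is used for positions; 3-bromo-2,4-dimethylaniline and (3S)-3-methylpentanoic acid are taken as catalogue compounds; the sense of induction of the iridium catalyst is assigned by analogy, and the mirror-image ligand is used if it proves opposite.

Step 1
Reactants: 1 3-bromo-2,4-dimethylaniline
Product: 3 3-bromo-2,4-dimethylphenol, via arenediazonium hydrogensulfate 2 (not isolated)
Conditions: NaNO2, aq. H2SO4, 0–5 °C; then aq. H2SO4, 100 °C
Reagents that add atoms: water, O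
Why: Diazotisation and hydrolytic dediazoniation (phenol synthesis from an arenediazonium salt) exchange NH2 for OH and leave the flanked aryl bromide untouched.

Step 2
Reactants: 3 3-bromo-2,4-dimethylphenol
Product: 4 (3-bromo-2,4-dimethylphenoxy)tri(propan-2-yl)silane
Conditions: TIPSCl, imidazole, DMF, 40 °C
Reagents that add atoms: chlorotri(propan-2-yl)silane (TIPSCl), CC(C)[Si](Cl)(C(C)C)C(C)C
Why: Silylation of the phenol gives an aryl silyl ether that should withstand the palladium, organolithium, Lewis-acid and hydride steps and is later removed by fluoride without touching ketal or carbonate.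

Step 3
Reactants: 4 (3-bromo-2,4-dimethylphenoxy)tri(propan-2-yl)silane; 5 N-methoxy-N-methylprop-2-enamide
Product: 6 (E)-3-[2,6-dimethyl-3-(triisopropylsilyloxy)phenyl]-N-methoxy-N-methylprop-2-enamide
Conditions: Pd2(dba)3 (2 mol %), [HP(t-Bu)3]BF4 (8 mol %), Cy2NMe, 1,4-dioxane, 100 °C
Reagents that add atoms: none
Why: Mizoroki–Heck reaction in which the bulky electron-rich phosphine permits oxidative addition at the di-ortho-substituted bromide and syn β-hydride elimination gives the E-alkene (C5–C6 bond).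

Step 4
Reactants: 6 (E)-3-[2,6-dimethyl-3-(triisopropylsilyloxy)phenyl]-N-methoxy-N-methylprop-2-enamide
Product: 7 3-[2,6-dimethyl-3-(triisopropylsilyloxy)phenyl]-N-methoxy-N-methylpropanamide
Conditions: H2 (1 atm), 10% Pd/C, EtOAc, rt
Reagents that add atoms: none
Why: Heterogeneous catalytic hydrogenation saturates the conjugated alkene, while the aryl silyl ether and the N-methoxy-N-methylamide persist under these mild conditions.

Step 5
Reactants: 7 3-[2,6-dimethyl-3-(triisopropylsilyloxy)phenyl]-N-methoxy-N-methylpropanamide; 8 2-(prop-2-yn-1-yloxy)oxane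
Product: 10 1-[2,6-dimethyl-3-(triisopropylsilyloxy)phenyl]-6-(oxan-2-yloxy)hex-4-yn-3-one, via lithium acetylide 9 (not isolated)
Conditions: n-BuLi, THF, −78 °C; then 7, −78 to 0 °C; aq. NH4Cl
Reagents that add atoms: none
Why: Weinreb ketone synthesis, in which the chelated tetrahedral adduct of the alkynyllithium prevents double addition and releases the ynone (C8–C9 bond) on work-up.

Step 6
Reactants: 10 1-[2,6-dimethyl-3-(triisopropylsilyloxy)phenyl]-6-(oxan-2-yloxy)hex-4-yn-3-one
Product: 12 3-(2-{2-[2,6-dimethyl-3-(triisopropylsilyloxy)phenyl]ethyl}-1,3-dioxolan-2-yl)prop-2-yn-1-ol, via tetrahydropyranyl-protected ketal 11 (not isolated)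
Conditions: (Me3SiOCH2)2, Me3SiOTf (5 mol %), CH2Cl2, −78 to −20 °C; then MeOH, 0 °C; Et3N
Reagents that add atoms: 1,2-bis(trimethylsilyloxy)ethane, C[Si](C)(C)OCCO[Si](C)(C)C
Why: Silyl-triflate-catalysed ketalisation with the bis-silyl glycol should proceed at low temperature without conjugate addition to the ynone, and acid-catalysed methanolysis then removes the tetrahydropyranyl acetal, which is far more labile than the propargylic dioxolane.

Step 7
Reactants: 12 3-(2-{2-[2,6-dimethyl-3-(triisopropylsilyloxy)phenyl]ethyl}-1,3-dioxolan-2-yl)prop-2-yn-1-ol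
Product: 13 (E)-3-(2-{2-[2,6-dimethyl-3-(triisopropylsilyloxy)phenyl]ethyl}-1,3-dioxolan-2-yl)prop-2-en-1-ol
Conditions: NaAlH2(OCH2CH2OMe)2, THF, 0 °C; aq. potassium sodium tartrate
Reagents that add atoms: none
Why: Hydroxyl-directed trans-hydroalumination of the propargylic alcohol followed by protonolysis gives the E-allylic alcohol, and the propargylic ketal should be retained at this temperature.

Step 8
Reactants: 13 (E)-3-(2-{2-[2,6-dimethyl-3-(triisopropylsilyloxy)phenyl]ethyl}-1,3-dioxolan-2-yl)prop-2-en-1-ol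
Product: 14 (E)-3-(2-{2-[2,6-dimethyl-3-(triisopropylsilyloxy)phenyl]ethyl}-1,3-dioxolan-2-yl)prop-2-en-1-yl methyl carbonate
Conditions: ClCO2Me, pyridine, CH2Cl2, 0 °C
Reagents that add atoms: methyl chloroformate, COC(=O)Cl
Why: O-Acylation of the primary allylic alcohol with a chloroformate installs the carbonate leaving group while the phenol is still masked.

Step 9
Reactants: 14 (E)-3-(2-{2-[2,6-dimethyl-3-(triisopropylsilyloxy)phenyl]ethyl}-1,3-dioxolan-2-yl)prop-2-en-1-yl methyl carbonate
Product: 15 (E)-3-{2-[2-(3-hydroxy-2,6-dimethylphenyl)ethyl]-1,3-dioxolan-2-yl}prop-2-en-1-yl methyl carbonate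
Conditions: Bu4NF, AcOH, THF, 0 °C
Reagents that add atoms: none
Why: Fluoride-mediated cleavage of the aryl silyl ether under acetic acid buffering frees the phenol, and the buffered medium keeps the phenoxide from attacking the carbonate.

Step 10
Reactants: 15 (E)-3-{2-[2-(3-hydroxy-2,6-dimethylphenyl)ethyl]-1,3-dioxolan-2-yl}prop-2-en-1-yl methyl carbonate
Product: 16 (9S,10S)-9-vinyl-4,10-dimethyl-8,8-ethylenedioxy-bicyclic 1,4-dien-3-one
Conditions: [Ir(cod)Cl]2 (2.5 mol %), (R,R,Ra)-N,N-bis(1-phenylethyl)dinaphtho[2,1-d:1',2'-f][1,3,2]dioxaphosphepin-4-amine (5 mol %), n-PrNH2 pre-activation, DBU (1.0 equiv), THF (0.01 M), 50 °C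
Reagents that add atoms: none
Why: Proposed new method: a monovalent iridium–phosphoramidite complex ionises the allylic carbonate (loss of CO2 and methoxide) to a π-allyl complex, and the phenolate of 15 attacks its substituted terminus C9 through the para carbon C10 on the face opposite to the metal, giving a cross-conjugated dienone because C10 bears a methyl group and cannot rearomatise; the closest known reaction type is the iridium-catalysed intramolecular asymmetric allylic alkylative dearomatisation of para-tethered phenols to spirodienones, here transferred to a meta tether and a methyl-bearing para carbon. Ring B (C5–C6–C7–C8–C9–C10) closes in a six-membered exo mode, the allyl double bond staying outside the ring as the C9 vinyl group, whereas attack at the far terminus C12 would need an eight-membered ring. C9 is set by the catalyst, which fixes the allyl face that the nucleophile meets, and C10 is set relative to C9 by a chair-like transition state in which the metal-bound vinyl terminus is equatorial and points away from the arene while C9–H lies over ring A, which places vinyl and the C10 methyl cis. The step needs attack at C10 and not at C4: C4 is flanked by the ion-paired oxygen on C3 and by the tether carbon C5, whereas C10 has only C1–H as its second neighbour, and the fully substituted dioxolane carbon C8 carries no hydrogen that could be lost to form a diene. High dilution is relied on to suppress intermolecular O- and C-allylation.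

Step 11
Reactants: 16 (9S,10S)-9-vinyl-4,10-dimethyl-8,8-ethylenedioxy-bicyclic 1,4-dien-3-one
Product: 17 (9S,10S)-9-vinyl-4,10-dimethyl-8,8-ethylenedioxy-bicyclic 4-en-3-one
Conditions: [(Ph3P)CuH]6 (0.2 equiv), benzene, H2O (2 equiv), rt
Reagents that add atoms: none
Why: Copper hydride conjugate reduction delivers hydride to the β-carbon C1 of the disubstituted C1=C2 enone far faster than to the fully substituted C5, and the isolated vinyl group and the ketal are inert to it.

Step 12
Reactants: 17 (9S,10S)-9-vinyl-4,10-dimethyl-8,8-ethylenedioxy-bicyclic 4-en-3-one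
Product: 19 (5S,9S,10R)-9-vinyl-4,4,10-trimethyl-8,8-ethylenedioxy-trans-decalin-3-one, via lithium enolate 18 (not isolated)
Conditions: Li, NH3/THF, t-BuOH (1.0 equiv), −78 °C; isoprene; then MeI, −78 to −33 °C
Reagents that add atoms: iodomethane, CI
Why: Dissolving-metal reduction of the enone with enolate trapping (reductive alkylation) protonates C5 axially, anti to the C10 methyl, to set the trans ring fusion, and the regiodefined C3–C4 enolate is methylated at C4 to the gem-dimethyl ketone.

Step 13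
Reactants: 19 (5S,9S,10R)-9-vinyl-4,4,10-trimethyl-8,8-ethylenedioxy-trans-decalin-3-one
Product: 20 (3S,5S,9S,10R)-9-vinyl-4,4,10-trimethyl-8,8-ethylenedioxy-trans-decalin-3-ol
Conditions: LiBH(s-Bu)3, THF, −78 °C; aq. NH4Cl
Reagents that add atoms: none
Why: Ketone reduction with a bulky trialkylborohydride, which approaches along the equatorial trajectory and avoids the axial hydrogens on C1 and C5, should give the axial C3 alcohol trans to the C10 methyl.

Step 14
Reactants: 20 (3S,5S,9S,10R)-9-vinyl-4,4,10-trimethyl-8,8-ethylenedioxy-trans-decalin-3-ol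
Product: 21 tert-butyldimethylsilyl ether of 20
Conditions: TBSOTf, 2,6-lutidine, CH2Cl2, 0 °C to rt
Reagents that add atoms: tert-butyldimethylsilyl trifluoromethanesulfonate (TBSOTf), CC(C)(C)[Si](C)(C)OS(=O)(=O)C(F)(F)F
Why: Silylation with the silyl triflate protects the hindered axial alcohol for the later enolate and organometallic steps.

Step 15
Reactants: 22 but-2-yn-1-ol
Product: 23 tert-butyl(but-2-yn-1-yloxy)diphenylsilane
Conditions: TBDPSCl, imidazole, DMF, rt
Reagents that add atoms: tert-butyl(chloro)diphenylsilane (TBDPSCl), CC(C)(C)[Si](Cl)(c1ccccc1)c1ccccc1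
Why: Silylation of the primary propargylic alcohol gives an ether that should survive the later acidic ketal cleavage.

Step 16
Reactants: 23 tert-butyl(but-2-yn-1-yloxy)diphenylsilane
Product: 25 (E)-tert-butyl[(3-iodobut-2-en-1-yl)oxy]diphenylsilane, via alkenylzirconocene chloride 24 (not isolated)
Conditions: Cp2Zr(H)Cl, THF, 50 °C; then I2, 0 °C
Reagents that add atoms: iodine, II
Why: syn-Hydrozirconation with equilibration places zirconium on the methyl-bearing alkyne carbon, and iododemetalation with retention gives the E-alkenyl iodide (iodine trans to the CH2O group).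

Step 17
Reactants: 21 tert-butyldimethylsilyl ether of 20; 25 (E)-tert-butyl[(3-iodobut-2-en-1-yl)oxy]diphenylsilane
Product: 27 (3S,5S,9S,10R,13E)-3-(tert-butyldimethylsilyloxy)-15-(tert-butyldiphenylsilyloxy)-8,8-ethylenedioxy-17-norlabd-13-ene, via B-alkyl-9-borabicyclononane 26 (not isolated)
Conditions: 9-BBN, THF, 60 °C; then 25, Pd(dppf)Cl2 (5 mol %), AsPh3, Cs2CO3, DMF/H2O, rt
Reagents that add atoms: none
Why: Anti-Markovnikov hydroboration of the terminal vinyl group and B-alkyl Suzuki–Miyaura coupling, which retains the alkenyl iodide geometry, join C12 to C13 and install the E-configured C13=C14 bond.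

Step 18
Reactants: 27 (3S,5S,9S,10R,13E)-3-(tert-butyldimethylsilyloxy)-15-(tert-butyldiphenylsilyloxy)-8,8-ethylenedioxy-17-norlabd-13-ene
Product: 28 (3S,5S,9S,10R,13E)-3-(tert-butyldimethylsilyloxy)-15-(tert-butyldiphenylsilyloxy)-17-norlabd-13-en-8-one
Conditions: PPTS, acetone/H2O, 60 °C
Reagents that add atoms: water, O
Why: Mild acid-catalysed ketal hydrolysis frees the C8 ketone without loss of either silyl ether, and C9 remains in its favoured equatorial configuration.

Step 19
Reactants: 28 (3S,5S,9S,10R,13E)-3-(tert-butyldimethylsilyloxy)-15-(tert-butyldiphenylsilyloxy)-17-norlabd-13-en-8-one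
Product: 30 (3S,5S,9S,10R,13E)-3-(tert-butyldimethylsilyloxy)-15-(tert-butyldiphenylsilyloxy)-17-norlabda-7,13-dien-8-yl trifluoromethanesulfonate, via potassium enolate 29 (not isolated)
Conditions: KN(SiMe3)2, THF, −78 °C; then PhNTf2, −78 to 0 °C
Reagents that add atoms: N-phenylbis(trifluoromethanesulfonimide) (PhNTf2), O=S(=O)(N(c1ccccc1)S(=O)(=O)C(F)(F)F)C(F)(F)F
Why: Kinetic deprotonation at the unhindered C7 methylene (C9 is a hindered methine next to quaternary C10) followed by O-sulfonylation gives the Δ7 enol triflate regioselectively.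

Step 20
Reactants: 30 (3S,5S,9S,10R,13E)-3-(tert-butyldimethylsilyloxy)-15-(tert-butyldiphenylsilyloxy)-17-norlabda-7,13-dien-8-yl trifluoromethanesulfonate
Product: 31 (3S,5S,9R,10S,13E)-3-(tert-butyldimethylsilyloxy)-15-(tert-butyldiphenylsilyloxy)labda-7,13-diene
Conditions: Fe(acac)3 (5 mol %), MeMgBr, THF/NMP, −30 °C
Reagents that add atoms: methylmagnesium bromide, C[Mg]Br
Why: Iron-catalysed cross-coupling of the alkenyl triflate with the methyl Grignard reagent installs C17 on C8 and fixes the C7=C8 double bond.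

Step 21
Reactants: 31 (3S,5S,9R,10S,13E)-3-(tert-butyldimethylsilyloxy)-15-(tert-butyldiphenylsilyloxy)labda-7,13-diene
Product: 32 (3S,5S,9R,10S,13E)-labda-7,13-diene-3,15-diol
Conditions: Bu4NF, THF, 60 °C
Reagents that add atoms: none
Why: Fluoride-mediated desilylation removes both silyl ethers, warming being needed for the hindered axial C3 ether.

Step 22
Reactants: 32 (3S,5S,9R,10S,13E)-labda-7,13-diene-3,15-diol; 33 (3S)-3-methylpentanoic acid
Product: 34 (3S,5S,9R,10S,13E)-3-hydroxylabda-7,13-dien-15-yl (3S)-3-methylpentanoate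
Conditions: DCC, DMAP (cat.), CH2Cl2, 0 °C
Reagents that add atoms: none
Why: Steglich esterification, in which the primary allylic C15 hydroxyl should react far faster than the axial neopentyl-type C3 hydroxyl, while the β-stereocentre of the acid cannot epimerise.

Step 23
Reactants: 34 (3S,5S,9R,10S,13E)-3-hydroxylabda-7,13-dien-15-yl (3S)-3-methylpentanoate; 35 2,2-dimethyl-1,3-dioxane-4,6-dione
Product: 36 (3S,5S,9R,10S,13E)-15-[(3S)-3-methylpentanoyloxy]labda-7,13-dien-3-yl hydrogen malonate
Conditions: toluene, 100 °C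
Reagents that add atoms: none
Why: Thermal alcoholysis of the cyclic acylal with loss of acetone (ring-opening acylation) delivers the malonic half-ester directly, with no protecting group on the acid.

Compound list
1 | 3-bromo-2,4-dimethylaniline | Cc1ccc(N)c(C)c1Br | starting material
2 | 3-bromo-2,4-dimethylbenzenediazonium hydrogensulfate (not isolated) | Cc1ccc([N+]#N)c(C)c1Br.OS(=O)(=O)[O-] | intermediate
3 | 3-bromo-2,4-dimethylphenol | Cc1ccc(O)c(C)c1Br | intermediate
4 | (3-bromo-2,4-dimethylphenoxy)tri(propan-2-yl)silane | Cc1ccc(O[Si](C(C)C)(C(C)C)C(C)C)c(C)c1Br | intermediate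
5 | N-methoxy-N-methylprop-2-enamide | C=CC(=O)N(C)OC | starting material
6 | (E)-3-[2,6-dimethyl-3-(triisopropylsilyloxy)phenyl]-N-methoxy-N-methylprop-2-enamide | CON(C)C(=O)/C=C/c1c(C)ccc(O[Si](C(C)C)(C(C)C)C(C)C)c1C | intermediate
7 | 3-[2,6-dimethyl-3-(triisopropylsilyloxy)phenyl]-N-methoxy-N-methylpropanamide | CON(C)C(=O)CCc1c(C)ccc(O[Si](C(C)C)(C(C)C)C(C)C)c1C | intermediate
8 | 2-(prop-2-yn-1-yloxy)oxane (tetrahydropyranyl ether of propargyl alcohol; racemic acetal) | C#CCOC1CCCCO1 | starting material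
9 | lithium acetylide of 8 (not isolated) | [Li]C#CCOC1CCCCO1 | intermediate
10 | 1-[2,6-dimethyl-3-(triisopropylsilyloxy)phenyl]-6-(oxan-2-yloxy)hex-4-yn-3-one | Cc1ccc(O[Si](C(C)C)(C(C)C)C(C)C)c(C)c1CCC(=O)C#CCOC1CCCCO1 | intermediate
11 | 2-{2-[2,6-dimethyl-3-(triisopropylsilyloxy)phenyl]ethyl}-2-[3-(oxan-2-yloxy)prop-1-yn-1-yl]-1,3-dioxolane (not isolated) | Cc1ccc(O[Si](C(C)C)(C(C)C)C(C)C)c(C)c1CCC1(C#CCOC2CCCCO2)OCCO1 | intermediate
12 | 3-(2-{2-[2,6-dimethyl-3-(triisopropylsilyloxy)phenyl]ethyl}-1,3-dioxolan-2-yl)prop-2-yn-1-ol | Cc1ccc(O[Si](C(C)C)(C(C)C)C(C)C)c(C)c1CCC1(C#CCO)OCCO1 | intermediate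
13 | (E)-3-(2-{2-[2,6-dimethyl-3-(triisopropylsilyloxy)phenyl]ethyl}-1,3-dioxolan-2-yl)prop-2-en-1-ol | Cc1ccc(O[Si](C(C)C)(C(C)C)C(C)C)c(C)c1CCC1(/C=C/CO)OCCO1 | intermediate
14 | (E)-3-(2-{2-[2,6-dimethyl-3-(triisopropylsilyloxy)phenyl]ethyl}-1,3-dioxolan-2-yl)prop-2-en-1-yl methyl carbonate | COC(=O)OC/C=C/C1(OCCO1)CCc1c(C)c(O[Si](C(C)C)(C(C)C)C(C)C)ccc1C | intermediate
15 | (E)-3-{2-[2-(3-hydroxy-2,6-dimethylphenyl)ethyl]-1,3-dioxolan-2-yl}prop-2-en-1-yl methyl carbonate (key-step precursor) | COC(=O)OC/C=C/C1(OCCO1)CCc1c(C)c(O)ccc1C | intermediate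
16 | (9S,10S)-9-vinyl-4,10-dimethyl-8,8-ethylenedioxy-bicyclic 1,4-dien-3-one (labdane numbering; vinyl cis to the C10 methyl) | C=C[C@@H]1C2(OCCO2)CCC3=C(C)C(=O)C=C[C@@]13C | intermediate
17 | (9S,10S)-9-vinyl-4,10-dimethyl-8,8-ethylenedioxy-bicyclic 4-en-3-one | C=C[C@@H]1C2(OCCO2)CCC3=C(C)C(=O)CC[C@@]13C | intermediate
18 | lithium C3 enolate of the trans-fused 4-methyl ketone (not isolated) | C=C[C@@H]1C2(OCCO2)CC[C@@H]3C(C)=C(O[Li])CC[C@@]13C | intermediate
19 | (5S,9S,10R)-9-vinyl-4,4,10-trimethyl-8,8-ethylenedioxy-trans-decalin-3-one | C=C[C@@H]1C2(OCCO2)CC[C@@H]3C(C)(C)C(=O)CC[C@@]13C | intermediate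
20 | (3S,5S,9S,10R)-9-vinyl-4,4,10-trimethyl-8,8-ethylenedioxy-trans-decalin-3-ol (axial hydroxyl) | C=C[C@@H]1C2(OCCO2)CC[C@@H]3C(C)(C)[C@@H](O)CC[C@@]13C | intermediate
21 | tert-butyldimethylsilyl ether of 20 | C=C[C@@H]1C2(OCCO2)CC[C@@H]3C(C)(C)[C@@H](O[Si](C)(C)C(C)(C)C)CC[C@@]13C | intermediate
22 | but-2-yn-1-ol | CC#CCO | starting material
23 | tert-butyl(but-2-yn-1-yloxy)diphenylsilane | CC#CCO[Si](c1ccccc1)(c1ccccc1)C(C)(C)C | intermediate
24 | (E)-alkenylzirconocene chloride (not isolated) | C/C(=C\CO[Si](c1ccccc1)(c1ccccc1)C(C)(C)C)[Zr](Cl)(C1C=CC=C1)C1C=CC=C1 | intermediate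
25 | (E)-tert-butyl[(3-iodobut-2-en-1-yl)oxy]diphenylsilane | C/C(I)=C\CO[Si](c1ccccc1)(c1ccccc1)C(C)(C)C | intermediate
26 | B-alkyl-9-borabicyclo[3.3.1]nonane with boron on C12 (not isolated) | C(C[C@@H]1C2(OCCO2)CC[C@@H]3C(C)(C)[C@@H](O[Si](C)(C)C(C)(C)C)CC[C@@]13C)B1C2CCCC1CCC2 | intermediate
27 | (3S,5S,9S,10R,13E)-3-(tert-butyldimethylsilyloxy)-15-(tert-butyldiphenylsilyloxy)-8,8-ethylenedioxy-17-norlabd-13-ene | CC(C)(C)[Si](OC/C=C(\C)CC[C@@H]1C2(OCCO2)CC[C@@H]3C(C)(C)[C@@H](O[Si](C)(C)C(C)(C)C)CC[C@@]13C)(c1ccccc1)c1ccccc1 | intermediate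
28 | (3S,5S,9S,10R,13E)-3-(tert-butyldimethylsilyloxy)-15-(tert-butyldiphenylsilyloxy)-17-norlabd-13-en-8-one | CC(C)(C)[Si](OC/C=C(\C)CC[C@@H]1C(=O)CC[C@@H]2C(C)(C)[C@@H](O[Si](C)(C)C(C)(C)C)CC[C@@]12C)(c1ccccc1)c1ccccc1 | intermediate
29 | potassium Δ7 enolate of 28 (not isolated) | CC(C)(C)[Si](OC/C=C(\C)CC[C@@H]1C(O[K])=CC[C@@H]2C(C)(C)[C@@H](O[Si](C)(C)C(C)(C)C)CC[C@@]12C)(c1ccccc1)c1ccccc1 | intermediate
30 | (3S,5S,9S,10R,13E)-3-(tert-butyldimethylsilyloxy)-15-(tert-butyldiphenylsilyloxy)-17-norlabda-7,13-dien-8-yl trifluoromethanesulfonate | CC(C)(C)[Si](OC/C=C(\C)CC[C@@H]1C(OS(=O)(=O)C(F)(F)F)=CC[C@@H]2C(C)(C)[C@@H](O[Si](C)(C)C(C)(C)C)CC[C@@]12C)(c1ccccc1)c1ccccc1 | intermediate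
31 | (3S,5S,9R,10S,13E)-3-(tert-butyldimethylsilyloxy)-15-(tert-butyldiphenylsilyloxy)labda-7,13-diene | CC(C)(C)[Si](OC/C=C(\C)CC[C@@H]1C(C)=CC[C@@H]2C(C)(C)[C@@H](O[Si](C)(C)C(C)(C)C)CC[C@@]12C)(c1ccccc1)c1ccccc1 | intermediate
32 | (3S,5S,9R,10S,13E)-labda-7,13-diene-3,15-diol | OC/C=C(\C)CC[C@@H]1C(C)=CC[C@@H]2C(C)(C)[C@@H](O)CC[C@@]12C | intermediate
33 | (3S)-3-methylpentanoic acid | CC[C@H](C)CC(=O)O | starting material
34 | (3S,5S,9R,10S,13E)-3-hydroxylabda-7,13-dien-15-yl (3S)-3-methylpentanoate | CC[C@H](C)CC(=O)OC/C=C(\C)CC[C@@H]1C(C)=CC[C@@H]2C(C)(C)[C@@H](O)CC[C@@]12C | intermediate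
35 | 2,2-dimethyl-1,3-dioxane-4,6-dione (Meldrum's acid) | CC1(C)OC(=O)CC(=O)O1 | starting material
36 | (3S,5S,9R,10S,13E)-15-[(3S)-3-methylpentanoyloxy]labda-7,13-dien-3-yl hydrogen malonate (CNP0234792.1) | CC[C@H](C)CC(=O)OC/C=C(\C)CC[C@@H]1C(C)=CC[C@@H]2C(C)(C)[C@@H](OC(=O)CC(=O)O)CC[C@@]12C | target

Total step count: 23 steps (21 on the main line, 2 for the side-chain iodide).
Longest linear sequence: 21 steps (1 to 36 through steps 1–14 and 17–23).

Steps most likely to fail

Step 10. The cyclisation may suffer from attack through the ortho carbon C4 in place of C10, from formation of the trans C9/C10 relationship (allyl unit stacked over ring A), or from intermolecular O- or C-allylation outcompeting ring closure. The fallback reverses the polarity of the same ring closure with known chemistry. It sets out from carbonate 14. Pd-catalysed silylation with Me3SiSiMe3 (Pd(dba)2, LiCl, DMF) should give the (E)-allyltrimethylsilane F1. Buffered Bu4NF/AcOH at 0 °C then frees the phenol to give the allylsilane phenol F2. Oxidation with PhI(OAc)2 in (CF3)2CHOH at −10 °C is an oxidative dearomatisation of a para-alkylphenol with allylsilane trapping (an umpoled Hosomi–Sakurai reaction). It should form the same C9–C10 bond and give the racemic cis dienone F3. Resolution by preparative chromatography on a chiral stationary phase returns to 16.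

Step 17. Hydroboration may be sluggish at the vinyl group, which sits between quaternary C10 and the ketal carbon C8, and the hindered borane may transmetalate slowly and lose boron by protonolysis. The fallback sets out from 21. Hydroboration with the small reagent BH3·SMe2 and NaOH/H2O2 oxidation should give the primary alcohol F4. I2/PPh3/imidazole converts it into the iodide F5. Iodine–lithium exchange with t-BuLi at −78 °C and transmetalation with ZnCl2 give the alkylzinc chloride F6. Negishi coupling of F6 with 25 (Pd(PPh3)4, THF) returns to 27.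

Step 23. Acylation of the axial, neopentyl-type C3 hydroxyl may stay incomplete, and the half-ester may lose CO2 at the temperature needed. The fallback sets out from 34. DCC/DMAP coupling with 3-oxo-3-[2-(trimethylsilyl)ethoxy]propanoic acid, an acylation that tolerates hindered alcohols, should give the mixed malonate F7. Bu4NF in THF at rt then removes the 2-(trimethylsilyl)ethyl group by fluoride-induced fragmentation and returns to 36.

Further compounds
F1 | step 10 | (E)-[3-(2-{2-[2,6-dimethyl-3-(triisopropylsilyloxy)phenyl]ethyl}-1,3-dioxolan-2-yl)prop-2-en-1-yl]trimethylsilane | C[Si](C)(C)C/C=C/C1(OCCO1)CCc1c(C)c(O[Si](C(C)C)(C(C)C)C(C)C)ccc1C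
F2 | step 10 | 2,4-dimethyl-3-(2-{2-[(E)-3-(trimethylsilyl)prop-1-en-1-yl]-1,3-dioxolan-2-yl}ethyl)phenol | C[Si](C)(C)C/C=C/C1(OCCO1)CCc1c(C)c(O)ccc1C
F3 | step 10 | racemic cis dienone (racemate of 16) | C=C[C@@H]1C2(OCCO2)CCC3=C(C)C(=O)C=C[C@@]13C.C=C[C@H]1C2(OCCO2)CCC3=C(C)C(=O)C=C[C@]13C
F4 | step 17 | primary alcohol from hydroboration–oxidation of 21 (C12 hydroxyl) | OCC[C@@H]1C2(OCCO2)CC[C@@H]3C(C)(C)[C@@H](O[Si](C)(C)C(C)(C)C)CC[C@@]13C
F5 | step 17 | primary iodide from F4 (C12 iodide) | ICC[C@@H]1C2(OCCO2)CC[C@@H]3C(C)(C)[C@@H](O[Si](C)(C)C(C)(C)C)CC[C@@]13C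
F6 | step 17 | alkylzinc chloride from F5 | Cl[Zn]CC[C@@H]1C2(OCCO2)CC[C@@H]3C(C)(C)[C@@H](O[Si](C)(C)C(C)(C)C)CC[C@@]13C
F7 | step 23 | (3S,5S,9R,10S,13E)-15-[(3S)-3-methylpentanoyloxy]labda-7,13-dien-3-yl 2-(trimethylsilyl)ethyl malonate | CC[C@H](C)CC(=O)OC/C=C(\C)CC[C@@H]1C(C)=CC[C@@H]2C(C)(C)[C@@H](OC(=O)CC(=O)OCC[Si](C)(C)C)CC[C@@]12C
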